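The route takes the carboxyl carbon off as CO2. In the target, chain carbon C2 carries three things: the acid group, the E-C3=C4 alkene, and a double bond to the CH that bears the sec-butyl group. The hydrogen of this CH faces the carboxyl. This pattern arises when H and CO2 are delivered to one face of an alkyne attached to that E-alkene. A single copper hydride hydrocarboxylation therefore makes the last C–C bond, frees the acid and fixes the trisubstituted alkene. It closes no ring and leaves the dihydropyranone ring alone. Its precursor is the whole skeleton less one carbon: the 3-acyl-4-hydroxy-5,6-dihydropyran-2-one bearing an E-enyne chain, its acidic enol silylated beforehand.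

Key step: step 10

Assumption: the antipode of the diphosphine in step 8 is the one that a trial run shows to give the R lactone. 3,5-t-Bu-MeOBIPHEP = (6,6'-dimethoxybiphenyl-2,2'-diyl)bis[bis(3,5-di-tert-butylphenyl)phosphine]. Compound 13 is drawn as the dione although it rests largely as its 4-hydroxy enol. IMes = 1,3-dimesitylimidazol-2-ylidene.

Step 1
Reactants: 1 (R)-citronellal
Product: 2 (1E,4R)-1-iodo-4,8-dimethylnona-1,7-diene
Conditions: CrCl2 (6 equiv), CHI3 (2 equiv), 1,4-dioxane/THF (6:1), 0 °C to rt
Reagents that add atoms: iodoform, IC(I)I
Why: Takai olefination, in which the gem-dichromium species made from CHI3 and divalent chromium adds to the unhindered aldehyde and eliminates to favour the E-iodoalkene (the dioxane-rich solvent is chosen to raise that preference), while the methyl-bearing centre β to the carbonyl and the trisubstituted alkene are not touched.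

Step 2
Reactants: 2 (1E,4R)-1-iodo-4,8-dimethylnona-1,7-diene
Product: 4 (4R,6E)-7-iodo-4-methylhept-6-enal, via vicinal diol 3 (not isolated)
Conditions: OsO4 (2 mol %), NMO (1.05 equiv), acetone/H2O, 0 °C; then NaIO4 (1.5 equiv), rt
Reagents that add atoms: N-methylmorpholine N-oxide, C[N+]1([O-])CCOCC1; water, O (oxygen relayed through OsO4)
Why: Catalytic osmium tetroxide dihydroxylation followed by periodate glycol cleavage (a stepwise Lemieux–Johnson sequence in one flask), in which the electrophilic oxidant, limited by one equivalent of NMO, should take the electron-rich trisubstituted alkene rather than the iodine-deactivated disubstituted one.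

Step 3
Reactants: 4 (4R,6E)-7-iodo-4-methylhept-6-enal
Product: 5 (4R,6E)-7-iodo-4-methylhept-6-enoic acid
Conditions: NaClO2, NaH2PO4, 2-methylbut-2-ene, t-BuOH/H2O, 0 °C to rt
Reagents that add atoms: sodium chlorite, [Na+].[O-]Cl=O
Why: Pinnick oxidation, whose buffered chlorous acid converts only the aldehyde, the scavenger alkene removing hypochlorous acid before it can add to the iodoalkene.

Step 4
Reactants: 6 (S)-2-methylbutan-1-ol
Product: 7 (S)-2-methylbutanal
Conditions: TEMPO (1 mol %), KBr (10 mol %), aq NaOCl/NaHCO3 (pH 9.5), CH2Cl2, 0 °C
Reagents that add atoms: none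
Why: Anelli oxidation, a fast oxoammonium-mediated oxidation in a cold, buffered two-phase medium that stops at the aldehyde and gives the α-centre little chance to enolise, the dried CH2Cl2 solution being used at once.

Step 5
Reactants: 7 (S)-2-methylbutanal
Product: 8 (S)-1,1-dibromo-3-methylpent-1-ene
Conditions: CBr4 (2 equiv), PPh3 (4 equiv), CH2Cl2, 0 °C
Reagents that add atoms: carbon tetrabromide, BrC(Br)(Br)Br
Why: First half of the Corey–Fuchs homologation, a Wittig reaction with the weakly basic dibromomethylene ylide, so the α-stereocentre becomes a configurationally safe allylic centre without passing through an enolate.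

Step 6
Reactants: 8 (S)-1,1-dibromo-3-methylpent-1-ene
Product: 10 (S)-3-methylpent-1-yne, via lithium acetylide 9 (not isolated)
Conditions: n-BuLi (2.05 equiv), THF, −78 °C to 0 °C; H2O; kept as a dried and assayed THF/hexane solution
Reagents that add atoms: none
Why: Second half of the Corey–Fuchs homologation (bromine–lithium exchange, α-elimination with 1,2-hydride shift of the Fritsch–Buttenberg–Wiechell type, deprotonation, quench), in which the propargylic C–H is too weakly acidic for the small excess of base at low temperature, and handling in solution avoids loss of the volatile alkyne.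

Step 7
Reactants: 5 (4R,6E)-7-iodo-4-methylhept-6-enoic acid; 10 (S)-3-methylpent-1-yne (1.5–2 equiv)
Product: 11 (4R,6E,10S)-4,10-dimethyldodec-6-en-8-ynoic acid
Conditions: PdCl2(PPh3)2 (3 mol %), CuI (6 mol %), Et3N (5 equiv), THF, rt, degassed, closed flask; aq citric acid work-up
Reagents that add atoms: none
Why: Sonogashira coupling, in which oxidative addition of the vinyl iodide to zerovalent palladium and the reductive elimination both retain the E geometry, the acid travelling as its ammonium salt and neither stereocentre being involved.

Step 8
Reactants: 12 4-hydroxy-6-methyl-2H-pyran-2-one (triacetic acid lactone)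
Product: 13 (R)-6-methyloxane-2,4-dione
Conditions: Ru(OAc)2(3,5-t-Bu-MeOBIPHEP) (0.5 mol %), HBF4·OEt2 (1 mol %), H2 (60 bar), i-PrOH, 60 °C
Reagents that add atoms: none
Why: Enantioselective hydrogenation with a cationic divalent ruthenium diphosphine catalyst, a reaction type established for 2-pyrones of this kind, which saturates C5=C6 and leaves the enolised β-dicarbonyl, the C6 centre being set by the chiral pocket of the atropisomeric ligand (catalyst control).

Step 9
Reactants: 11 (4R,6E,10S)-4,10-dimethyldodec-6-en-8-ynoic acid; 13 (R)-6-methyloxane-2,4-dione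
Product: 15 (6R)-3-[(4R,6E,10S)-4,10-dimethyldodec-6-en-8-ynoyl]-4-hydroxy-6-methyl-5,6-dihydro-2H-pyran-2-one, via enol ester 14 (not isolated)
Conditions: DCC (1.1 equiv), DMAP (0.5 equiv), CH2Cl2, 0 °C to rt
Reagents that add atoms: none
Why: Steglich-type activation acylates the C4 enol oxygen, and DMAP then returns the acyl group through an acylpyridinium/enolate ion pair to ring C3 (Fries-type O-to-C migration), driven by the hydrogen-bonded tricarbonyl, with no stereocentre next to a reacting carbon.

Step 10
Reactants: 15 (6R)-3-[(4R,6E,10S)-4,10-dimethyldodec-6-en-8-ynoyl]-4-hydroxy-6-methyl-5,6-dihydro-2H-pyran-2-one; 16 carbon dioxide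
Product: 19 (2E,3E,6R)-9-[(6R)-4-hydroxy-6-methyl-2-oxo-5,6-dihydro-2H-pyran-3-yl]-6-methyl-2-[(2S)-2-methylbutylidene]-9-oxonon-3-enoic acid, via trimethylsilyl enol ether 17 (not isolated), via doubly silylated dienoate 18 (not isolated)
Conditions: HN(SiMe3)2, toluene, 50 °C, then volatiles off in vacuo; (IMes)CuF (10 mol %), HSi(OEt)3 (2 equiv), CO2 (1 atm), 1,4-dioxane, 70 °C; aq citric acid/THF, rt
Reagents that add atoms: carbon dioxide (16), O=C=O
Why: Proposed new method: with the acidic enol capped as 17, so that no proton source can turn the catalysis into plain semireduction or bind copper as a chelate, (IMes)CuF and HSi(OEt)3 form (IMes)CuH, which adds syn across the C≡C bond (H to the carbon next to the sec-butyl group, copper to the carbon next to CH=CH); CO2 then inserts into the Cu–C(sp2) bond with retention, the silane converts the copper carboxylate into silyl ester 18 and fresh copper hydride, and both silyl groups fall off in the acidic work-up. The closest known reaction type is the syn-hydrocarboxylation of aryl-substituted internal alkynes with CO2 and a hydrosilane catalysed by N-heterocyclic carbene complexes of monovalent copper; new here are a vinyl group in the role of the aryl group and a masked tricarbonyl as spectator. No ring is closed and no stereocentre is made; the only new stereo-element, the trisubstituted alkene with H cis to CO2H, follows from syn addition plus retentive carboxylation. Regioselectivity is needed and should come from two factors acting in the same direction, conjugation of the copper-bearing carbon with the adjacent alkene and the α-branching of the sec-butyl group, which keeps the bulky (IMes)Cu fragment away from that side. Chemoselectivity is needed as well: the alkyne should insert faster than the 1,2-disubstituted alkene, both carbonyl groups of 17 are vinylogous esters of the C4 silyloxy group on a tetrasubstituted C3=C4 bond and thus poor hydride acceptors, and the silane is held near two equivalents so that the dienoate is not reduced further. The medium is neutral, so the allylic sec-butyl centre, the chain methyl centre and ring C6 should keep their configuration, and no ester has to be cleaved afterwards.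

Compound list
1 | (R)-citronellal, (3R)-3,7-dimethyloct-6-enal | O=CC[C@H](C)CCC=C(C)C | starting material
2 | (1E,4R)-1-iodo-4,8-dimethylnona-1,7-diene | I/C=C/C[C@H](C)CCC=C(C)C | intermediate
3 | (6R,8E)-9-iodo-2,6-dimethylnon-8-ene-2,3-diol (both C3 epimers) | I/C=C/C[C@H](C)CCC(O)C(C)(C)O | intermediate
4 | (4R,6E)-7-iodo-4-methylhept-6-enal | I/C=C/C[C@H](C)CCC=O | intermediate
5 | (4R,6E)-7-iodo-4-methylhept-6-enoic acid | I/C=C/C[C@H](C)CCC(=O)O | intermediate
6 | (S)-2-methylbutan-1-ol | CC[C@H](C)CO | starting material
7 | (S)-2-methylbutanal | CC[C@H](C)C=O | intermediate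
8 | (S)-1,1-dibromo-3-methylpent-1-ene | CC[C@H](C)C=C(Br)Br | intermediate
9 | lithium (S)-3-methylpent-1-yn-1-ide | CC[C@H](C)C#C[Li] | intermediate
10 | (S)-3-methylpent-1-yne | CC[C@H](C)C#C | intermediate
11 | (4R,6E,10S)-4,10-dimethyldodec-6-en-8-ynoic acid | CC[C@H](C)C#C/C=C/C[C@H](C)CCC(=O)O | intermediate
12 | 4-hydroxy-6-methyl-2H-pyran-2-one (triacetic acid lactone) | CC1=CC(O)=CC(=O)O1 | starting material
13 | (R)-6-methyloxane-2,4-dione | O=C1CC(=O)C[C@@H](C)O1 | intermediate
14 | (2R)-2-methyl-6-oxo-3,6-dihydro-2H-pyran-4-yl (4R,6E,10S)-4,10-dimethyldodec-6-en-8-ynoate | CC[C@H](C)C#C/C=C/C[C@H](C)CCC(=O)OC1=CC(=O)O[C@H](C)C1 | intermediate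
15 | (6R)-3-[(4R,6E,10S)-4,10-dimethyldodec-6-en-8-ynoyl]-4-hydroxy-6-methyl-5,6-dihydro-2H-pyran-2-one | CC[C@H](C)C#C/C=C/C[C@H](C)CCC(=O)C1=C(O)C[C@@H](C)OC1=O | intermediate
16 | carbon dioxide | O=C=O | starting material
17 | 4-O-trimethylsilyl enol ether of 15 | CC[C@H](C)C#C/C=C/C[C@H](C)CCC(=O)C1=C(O[Si](C)(C)C)C[C@@H](C)OC1=O | intermediate
18 | triethoxysilyl ester of 19 with the ring enol still trimethylsilylated | CC[C@H](C)/C=C(\C=C\C[C@H](C)CCC(=O)C1=C(O[Si](C)(C)C)C[C@@H](C)OC1=O)C(=O)O[Si](OCC)(OCC)OCC | intermediate
19 | (2E,3E,6R)-9-[(6R)-4-hydroxy-6-methyl-2-oxo-5,6-dihydro-2H-pyran-3-yl]-6-methyl-2-[(2S)-2-methylbutylidene]-9-oxonon-3-enoic acid (CNP0281879.1) | CC[C@H](C)/C=C(\C=C\C[C@H](C)CCC(=O)C1=C(O)C[C@@H](C)OC1=O)C(=O)O | target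

Total step count: 10.
Longest linear sequence: 6 steps (steps 1, 2, 3, 7, 9, 10 from 1). The branch from 6 (steps 4, 5, 6, 7, 9, 10) is equally long.

Steps most likely to fail

Step 10. Several things may go wrong:
- Copper hydride may add with the wrong regiochemistry or to the alkene.
- The dienylcopper may be protonated, or carboxylated at its remote terminus, instead of at the metal-bearing carbon.
- The hydride may attack the masked tricarbonyl or reduce the dienoate further.

The fallback keeps the syn-addition logic but uses known tin and palladium chemistry, with CO as the carbon source. It sets out from 15 and comes back at 19.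
- Palladium-catalysed syn-hydrostannation (PdCl2(PPh3)2, Bu3SnH, THF, 0 °C) places tin on the alkyne carbon next to the alkene of a conjugated enyne and away from a branched substituent. It would give (6R)-3-[(4R,6E,8E,10S)-4,10-dimethyl-8-(tributylstannyl)dodeca-6,8-dienoyl]-4-hydroxy-6-methyl-5,6-dihydro-2H-pyran-2-one F1.
- Iododestannylation in the same flask (I2, 0 °C) with retention would give the corresponding 8-iodo diene, (6R)-3-[(4R,6E,8E,10S)-8-iodo-4,10-dimethyldodeca-6,8-dienoyl]-4-hydroxy-6-methyl-5,6-dihydro-2H-pyran-2-one F2.
- Palladium-catalysed hydroxycarbonylation (Pd(OAc)2, PPh3, CO 1 atm, H2O, Et3N, DMF, rt) would then deliver 19.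

Step 8. The hydrogenation may stall, may go on to saturate the enol double bond, or may show poor facial selectivity with the ligand at hand. The fallback buys the stereocentre instead of making it. It starts from neither 12 nor any other numbered compound, and it comes back to the route at 13.
- It sets out from commercial methyl (R)-3-hydroxybutanoate F3.
- F3 is condensed with an excess of the lithium enolate of tert-butyl acetate (LDA, THF, −78 to −20 °C, crossed Claisen condensation) to give tert-butyl (R)-5-hydroxy-3-oxohexanoate F4.
- Treatment with TFA in CH2Cl2 at rt removes the tert-butyl group and closes the lactone.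

Step 1. The chromium-mediated olefination may give incomplete E-selectivity, and the geometric isomers would be hard to separate and would carry through to the end. The fallback sets out from 1 and comes back at 2.
- Seyferth–Gilbert homologation with the Ohira–Bestmann reagent (K2CO3, MeOH, rt) is harmless here because 1 has no α-stereocentre. It would give (4R)-4,8-dimethylnon-7-en-1-yne F5.
- Hydrozirconation with Cp2Zr(H)Cl (THF, rt) is selective for the terminal alkyne over the trisubstituted alkene. It would give the (E)-alkenylzirconocene chloride F6.
- Iodinolysis (I2, 0 °C) with retention would give 2 as a single geometric isomer, at the cost of one more step.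

Further compounds
F1 | step 10 | (6R)-3-[(4R,6E,8E,10S)-4,10-dimethyl-8-(tributylstannyl)dodeca-6,8-dienoyl]-4-hydroxy-6-methyl-5,6-dihydro-2H-pyran-2-one | CC[C@H](C)/C=C(\C=C\C[C@H](C)CCC(=O)C1=C(O)C[C@@H](C)OC1=O)[Sn](CCCC)(CCCC)CCCC
F2 | step 10 | (6R)-3-[(4R,6E,8E,10S)-8-iodo-4,10-dimethyldodeca-6,8-dienoyl]-4-hydroxy-6-methyl-5,6-dihydro-2H-pyran-2-one | CC[C@H](C)/C=C(\C=C\C[C@H](C)CCC(=O)C1=C(O)C[C@@H](C)OC1=O)I
F3 | step 8 | methyl (R)-3-hydroxybutanoate (bought) | C[C@@H](O)CC(=O)OC
F4 | step 8 | tert-butyl (R)-5-hydroxy-3-oxohexanoate | C[C@@H](O)CC(=O)CC(=O)OC(C)(C)C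
F5 | step 1 | (4R)-4,8-dimethylnon-7-en-1-yne | C#CC[C@H](C)CCC=C(C)C
F6 | step 1 | chlorobis(cyclopentadienyl)[(1E,4R)-4,8-dimethylnona-1,7-dien-1-yl]zirconium | Cl[Zr](C1C=CC=C1)(C1C=CC=C1)/C=C/C[C@H](C)CCC=C(C)C
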